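## Numbering used throughout

1 prenol · 2 (2R)-epoxy alcohol · 3 (2S)-epoxy aldehyde · 4 resacetophenone · 5 bis(triisopropoxytitanium) phenolate of 4 · 6 anti epoxy alcohol · 7 cis diol (product of the key step) · 8 angelic acid · 9 angelic 2,4,6-trichlorobenzoic anhydride · 10 C3 angelate with tertiary alcohol · 11 isopropenyl compound · 12 primary allylic alcohol · 13 target.

## Analysis of the target

The target is a 2,3-dihydro-1-benzofuran: a benzene ring (C3a to C7a) fused to a five-membered oxygen ring (O1, C2, C3). The arene carries an acetyl group at C5 and a hydroxyl at C6 that are hydrogen-bonded to each other, so the aromatic half is 4 with its second oxygen as O1 and its free position para to the chelated hydroxyl as C3a. There are two stereocentres: C2 (R) bears the 3-acetoxyprop-1-en-2-yl group and C3 (R) bears the angelate. Side chain and ester oxygen lie on the same face (cis), which puts the hydrogen on C2 anti to the C3–O bond. The sensitive points follow from this. The benzylic ester at C3, ortho to O1 and para to the C6 oxygen, can leave together with the hydrogen on C2 to give an aromatic benzofuran. The Z-configured angelate isomerises to the E tiglate under nucleophilic catalysis, and the two esters must end up on different hydroxyls. The difficulty is thus to set the less stable cis C2/C3 pair in one enantiomeric form on a ring that tends to aromatise, preferably without protecting the phenol. The strategy rests on two facts: C3a is the nucleophilic carbon ortho to O1 of 4, and C3–C2–C1' with its two carbon substituents is a prenyl unit at the oxidation level of an epoxy aldehyde. C3 is the aldehyde carbon of 3 and C2 its epoxide carbon; the epoxide oxygen ends as a tertiary hydroxyl on C1', from which the oxygenated isopropenyl group is developed.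

## Retrosynthetic reasoning

13 to 12. The acetate C–O bond is cut first. In 12 the primary allylic hydroxyl is the only unhindered one, since the phenol is tied to the acetyl carbonyl, so the most labile ester goes on last by a selective acetylation.

12 to 11. The allylic C–O bond on the side chain is removed. The oxygen is brought in by allylic oxidation of the isopropenyl methyl group, so no differentiated primary oxygen has to be carried through the route. The forward reaction must oxidise the methyl group and not the C2–H, and must leave the electron-poor alkene of the angelate alone.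

11 to 10. The terminal alkene is traced back to the tertiary alcohol on C1'. The forward dehydration has to remove a methyl hydrogen and must not ionise the benzylic ester.

10 to 7 and 9. The angelate C–O bond is cut. In 7 the C3 hydroxyl is the only readily acylated alcohol, because the C1' hydroxyl is tertiary and the phenol is chelated, so no protecting group is needed. 9 comes from 8 by mixed-anhydride formation, chosen because it transfers the Z acid without isomerisation.

7 to 4 and 3 (key disconnection). C3–C3a and O1–C2 are cut together. 4 is a C,O-dinucleophile (ortho carbon and phenol oxygen) and 3 a 1,2-dielectrophile (aldehyde carbon and adjacent epoxide carbon). This is the only cut that uses a complete commercial arene and makes the ring, two bonds and both stereocentres in one operation from a single stereocentre. Forward, titanium phenolate 5 must add through the right ortho carbon, anti to the epoxide C–O bond, to give 6. The phenoxide must then open the epoxide at C2 (5-exo) with inversion, which turns anti into cis.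

3 to 2 to 1. The aldehyde is taken back to the primary alcohol and the epoxide to the alkene of 1. A Katsuki–Sharpless asymmetric epoxidation sets the only stereocentre that is introduced by a reagent; the ligand enantiomer of the D series is chosen for the (2R) configuration of 2.

## Alternatives that were turned down

Alternative 1: Rhodium-catalysed (2+2+2) cyclotrimerisation that makes the arene and the dihydrofuran together. The bonds cut are C3a–C7a, C6–C7 and C4–C5. The key-step product would be 1-[(2R,3R)-3-(tert-butyldimethylsilyloxy)-2-{3-(tert-butyldimethylsilyloxy)prop-1-en-2-yl}-6-ethoxy-2,3-dihydro-1-benzofuran-5-yl]ethanone (A1). It would form when the tethered diyne (3R,4R)-3-(tert-butyldimethylsilyloxy)-5-[(tert-butyldimethylsilyloxy)methyl]-4-(ethynyloxy)hex-5-en-1-yne (A2) takes up 4-ethoxybut-3-yn-2-one (A3) on a cationic monovalent rhodium centre.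
- For it: the tether dictates which carbons become C3a and C7a, so the site-selectivity question that step 3 must answer does not arise. On this point the alternative is stronger. Both stereocentres are set in open-chain chemistry.
- Against it: A2 is a terminal ynol ether of a secondary allylic alcohol, a class that hydrolyses and fragments easily, and it needs its own long enantioselective synthesis. The orientation of A3 (acetyl at C5, ethoxy at C6) rests only on electronic matching of two polarised alkynes. A1 still needs the aryl ethyl ether cleaved and two identical silyl ethers told apart before either ester can be attached.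
- Comparison: the chosen route takes the finished arene as 4, forms two bonds instead of three and uses no protecting group.

Alternative 2: Iridium-catalysed umpolung oxyallylation that closes C2–C3. The bond cut is C2–C3. The key-step product would be 1-[(2R,3R)-2-(3-acetoxyprop-1-en-2-yl)-3-hydroxy-6-(triisopropylsilyloxy)-2,3-dihydro-1-benzofuran-5-yl]ethanone (A4). Its precursor is the aryl enol ether 2-{[4-acetyl-2-formyl-5-(triisopropylsilyloxy)phenoxy]methylidene}propane-1,3-diyl diacetate (A5), whose two allylic acetates are equivalent. Ionisation of either gives an allyl–iridium species that becomes nucleophilic under transfer-hydrogenation conditions and adds through its oxygen-bearing terminus to the ortho formyl carbon.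
- For it: A4 already has the finished side chain with its acetate and a free C3 hydroxyl, so only angeloylation and desilylation remain. On end-game economy this is clearly better than the chosen route, which spends steps 6, 7 and 8 on the side chain.
- Against it: both stereocentres and their cis relationship must come from the catalyst in a strained bicyclic transition structure, with nothing in the substrate to favour cis. A4 is itself an allylic acetate and an allylic aryl ether and can ionise again under the same catalyst. The aryl ketone is a competing hydrogen acceptor. A5 requires a formylated, selectively silylated arene and an enol ether synthesis before any stereocentre exists.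
- Comparison: the chosen strategy offers a cis relationship that follows mechanistically from anti addition and inversion, and an absolute configuration taken from a dependable asymmetric epoxidation.

Alternative 3: Diels–Alder benzannulation onto a preformed chiral dihydrofuran. The bonds cut are C3a–C4 and C5–C6. The key-step product would be 1-[(2R,3R)-3-(tert-butyldimethylsilyloxy)-2-{3-(tert-butyldimethylsilyloxy)prop-1-en-2-yl}-6-hydroxy-2,3-dihydro-1-benzofuran-5-yl]ethanone (A6). The diene is the silyl ketene acetal (2R,3R)-3-(tert-butyldimethylsilyloxy)-2-[3-(tert-butyldimethylsilyloxy)prop-1-en-2-yl]-5-[2-(tert-butyldimethylsilyloxy)-2-methoxyethenyl]-2,3-dihydrofuran (A7), in which C6, C7, C7a and C3a form the diene. The dienophile is but-3-yn-2-one (A8), and the adduct aromatises by expelling its methoxy group.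
- For it: the orientation is reliable, since the nucleophilic diene terminus C3a meets the β-carbon of A8. Acetyl and hydroxyl arrive in their chelated ortho relationship. No site selectivity on an existing arene is required, a point on which this alternative is stronger than step 3.
- Against it: A7 is a 3-silyloxy-2,3-dihydrofuran enol ether that can aromatise to a furan by loss of the C3 oxygen under mild acid or heat, so both the diene and the cycloadduct can collapse the wrong way. A7 with its two stereocentres needs a long enantioselective synthesis. A6, like A1, still requires two silyl ethers to be differentiated.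
- Comparison: the chosen route reaches the same ring system from 4 and 3 in one operation and carries its main uncertainty in an early, cheap step.

Key step: step 3

Remark on the chemistry: the usual facial rule of the Katsuki–Sharpless epoxidation is assumed to hold for 1, so that the D-(−)-tartrate ester gives (2R)-2; 1, 4 and 8 are taken as commercial.

## Route

Step 1
Reactants: 1 3-methylbut-2-en-1-ol (prenol)
Product: 2 [(2R)-3,3-dimethyloxiran-2-yl]methanol
Conditions: Ti(OiPr)4 (5 mol %), D-(−)-diisopropyl tartrate (6 mol %), t-BuOOH (anhydrous, in isooctane), 4 Å MS, CH2Cl2, −20 °C; non-aqueous work-up, distillation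
Reagents that add atoms: tert-butyl hydroperoxide, CC(C)(C)OO
Why: Katsuki–Sharpless asymmetric epoxidation: alcohol and hydroperoxide bind to the tartrate-bridged tetravalent titanium and the peroxide oxygen is delivered to one enantiotopic face, which with the D-(−)-tartrate ester should be the one giving (2R). Work-up avoids water because 2 is volatile and water-soluble.

Step 2
Reactants: 2 [(2R)-3,3-dimethyloxiran-2-yl]methanol
Product: 3 (2S)-3,3-dimethyloxirane-2-carbaldehyde
Conditions: TEMPO (10 mol %), PhI(OAc)2 (1.1 equiv), CH2Cl2, 0 °C → rt; aq NaHCO3 wash, solution dried (MgSO4) and used directly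
Reagents that add atoms: none
Why: Oxoammonium (TEMPO) oxidation with PhI(OAc)2 as terminal oxidant stops at the aldehyde under non-basic conditions that leave the epoxide intact. The stereocentre is an epoxide carbon that cannot enolise; its descriptor changes from R to S only because the formyl group now outranks the ring carbon.

Step 3
Reactants: 4 1-(2,4-dihydroxyphenyl)ethanone (resacetophenone); 3 (2S)-3,3-dimethyloxirane-2-carbaldehyde
Product: 7 1-[(2S,3R)-3,6-dihydroxy-2-(2-hydroxypropan-2-yl)-2,3-dihydro-1-benzofuran-5-yl]ethanone, via bis(triisopropoxytitanium) phenolate 5 (not isolated), via anti epoxy alcohol 6 (not isolated)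
Conditions: 4, Ti(OiPr)4 (2.05 equiv), toluene, rt, iPrOH stripped with toluene under reduced pressure; toluene/CH2Cl2, 3 (1.3 equiv), −30 → 0 °C; aq potassium sodium tartrate (KNaC4H4O6)/NaHCO3, extraction; crude 6, K2CO3 (1.5 equiv), MeOH, 0 °C → rt
Reagents that add atoms: none
Why: Proposed new method: the closest known reaction types are the ortho-selective hydroxyalkylation of aryloxytitanium and aryloxymagnesium species by α-oxygenated aldehydes (a metal-templated Friedel–Crafts reaction) and the base-mediated 5-exo opening of epoxides by ortho phenoxides; joining the two on an epoxy aldehyde is new. Both phenols of 4 exchange onto tetravalent titanium to give 5; the titanium on the oxygen para to the acetyl group binds the formyl oxygen of 3 and passes the aldehyde carbon to the neighbouring ring carbon through a six-membered cyclic array, which forms C3–C3a, and the dienone then rearomatises. The ring carbon between the two aryloxytitanium groups is the more electron-rich one but is shielded on both sides by Ti(OiPr)3 units, so the bond should form at the carbon para to the chelated oxygen, which has only one such neighbour. C3 is controlled by the epoxide stereocentre of 3: the epoxide oxygen does not chelate the crowded titanium, the polar Felkin–Anh arrangement puts its C–O bond anti to the incoming arene, and the (S)-aldehyde should give the (R)-carbinol of anti epoxy alcohol 6. Titanium is washed out before base is added, because titanium-bound 2,3-epoxy alcohols open at the distal, here tertiary, carbon (6-endo, chromane), as acid would. K2CO3 in MeOH ionises only the phenol para to the acetyl group, and its oxygen attacks the secondary epoxide carbon from the rear in a 5-exo-tet SN2 closure of the dihydrofuran ring (O1–C2). The inversion at C2 converts the anti epoxy alcohol into the cis-(2S,3R) diol, so C2 traces back to the asymmetric epoxidation and C3 to 1,2-induction from it. Payne rearrangement is not expected to compete, since carbonate does not ionise the carbinol while the phenoxide is present in quantity.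

Step 4
Reactants: 8 (2Z)-2-methylbut-2-enoic acid (angelic acid)
Product: 9 (2Z)-2-methylbut-2-enoic 2,4,6-trichlorobenzoic anhydride
Conditions: 2,4,6-trichlorobenzoyl chloride (1.0 equiv), Et3N (1.05 equiv), toluene, 0 °C → rt; Et3N·HCl filtered off, concentrated, used crude
Reagents that add atoms: 2,4,6-trichlorobenzoyl chloride, O=C(Cl)c1c(Cl)cc(Cl)cc1Cl
Why: Mixed-anhydride formation of the Yamaguchi type by attack of the carboxylate of 8 on the acid chloride. No nucleophilic catalyst is present, so the Z alkene has no conjugate addition–elimination pathway and should keep its geometry.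

Step 5
Reactants: 7 1-[(2S,3R)-3,6-dihydroxy-2-(2-hydroxypropan-2-yl)-2,3-dihydro-1-benzofuran-5-yl]ethanone; 9 (2Z)-2-methylbut-2-enoic 2,4,6-trichlorobenzoic anhydride
Product: 10 (2S,3R)-5-acetyl-6-hydroxy-2-(2-hydroxypropan-2-yl)-2,3-dihydro-1-benzofuran-3-yl (2Z)-2-methylbut-2-enoate
Conditions: 9 (1.5 equiv), Et3N (1.5 equiv), toluene, 60–70 °C, no 4-dimethylaminopyridine
Reagents that add atoms: none
Why: Yamaguchi-type acylation at the unhindered angeloyl carbonyl (the other carbonyl is blocked by two ortho chlorines); leaving out the nucleophilic catalyst avoids the Michael addition–elimination that turns angelates into tiglates. The tertiary alcohol is too hindered and the chelated phenol too weakly nucleophilic to compete, and since the reaction occurs at oxygen, C3 keeps its configuration.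

Step 6
Reactants: 10 (2S,3R)-5-acetyl-6-hydroxy-2-(2-hydroxypropan-2-yl)-2,3-dihydro-1-benzofuran-3-yl (2Z)-2-methylbut-2-enoate
Product: 11 (2R,3R)-5-acetyl-6-hydroxy-2-(prop-1-en-2-yl)-2,3-dihydro-1-benzofuran-3-yl (2Z)-2-methylbut-2-enoate
Conditions: SOCl2 (1.5 equiv), pyridine (10 equiv), CH2Cl2, −20 → 0 °C
Reagents that add atoms: none
Why: E2 dehydration through the chlorosulfite with pyridine as base: one of six methyl hydrogens is removed in preference to the single hindered C2–H, as in the dehydration of other 2-(2-hydroxypropan-2-yl)dihydrobenzofurans. The basic medium and low temperature should keep the benzylic ester from ionising; the C2 descriptor changes from S to R only because the side chain loses CIP rank.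

Step 7
Reactants: 11 (2R,3R)-5-acetyl-6-hydroxy-2-(prop-1-en-2-yl)-2,3-dihydro-1-benzofuran-3-yl (2Z)-2-methylbut-2-enoate
Product: 12 (2R,3R)-5-acetyl-6-hydroxy-2-(3-hydroxyprop-1-en-2-yl)-2,3-dihydro-1-benzofuran-3-yl (2Z)-2-methylbut-2-enoate
Conditions: SeO2 (0.5 equiv), t-BuOOH (3 equiv), CH2Cl2, 0 °C → rt
Reagents that add atoms: tert-butyl hydroperoxide, CC(C)(C)OO (stoichiometric oxygen source); selenium dioxide, O=[Se]=O (carries the oxygen to carbon)
Why: SeO2 allylic oxidation with t-BuOOH as reoxidant (ene reaction, then [2,3]-sigmatropic shift): the 1,1-disubstituted alkene reacts and the methyl group is oxidised in preference to the hindered methine C2–H, which returns the double bond to its place. The conjugated, electron-poor alkene of the angelate should not enter the ene step, and the aryl methyl ketone is not attacked at room temperature.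

Step 8
Reactants: 12 (2R,3R)-5-acetyl-6-hydroxy-2-(3-hydroxyprop-1-en-2-yl)-2,3-dihydro-1-benzofuran-3-yl (2Z)-2-methylbut-2-enoate
Product: 13 (2R,3R)-2-[3-(acetyloxy)prop-1-en-2-yl]-5-acetyl-6-hydroxy-2,3-dihydro-1-benzofuran-3-yl (2Z)-2-methylbut-2-enoate
Conditions: Ac2O (1.2 equiv), pyridine, CH2Cl2, 0 °C
Reagents that add atoms: acetic anhydride, CC(=O)OC(C)=O
Why: Acetylation of the only unhindered hydroxyl. The phenol is held in the hydrogen bond to the acetyl carbonyl and should not be acylated at 0 °C without a nucleophilic catalyst.

## Compound list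

1 | 3-methylbut-2-en-1-ol (prenol) | CC(C)=CCO | starting material
2 | [(2R)-3,3-dimethyloxiran-2-yl]methanol | OC[C@H]1OC1(C)C | intermediate
3 | (2S)-3,3-dimethyloxirane-2-carbaldehyde | O=C[C@H]1OC1(C)C | intermediate
4 | 1-(2,4-dihydroxyphenyl)ethanone (resacetophenone) | CC(=O)c1ccc(O)cc1O | starting material
5 | [4-acetylbenzene-1,3-diylbis(oxy)]bis[tri(propan-2-yloxy)titanium] (bis(triisopropoxytitanium) phenolate of 4) | CC(=O)c1ccc(O[Ti](OC(C)C)(OC(C)C)OC(C)C)cc1O[Ti](OC(C)C)(OC(C)C)OC(C)C | intermediate
6 | 1-{5-[(R)-[(2R)-3,3-dimethyloxiran-2-yl](hydroxy)methyl]-2,4-dihydroxyphenyl}ethanone | CC(=O)c1cc([C@@H](O)[C@H]2OC2(C)C)c(O)cc1O | intermediate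
7 | 1-[(2S,3R)-3,6-dihydroxy-2-(2-hydroxypropan-2-yl)-2,3-dihydro-1-benzofuran-5-yl]ethanone | CC(C)(O)[C@H]1Oc2cc(O)c(C(C)=O)cc2[C@H]1O | intermediate
8 | (2Z)-2-methylbut-2-enoic acid (angelic acid) | C/C=C(/C)C(=O)O | starting material
9 | (2Z)-2-methylbut-2-enoic 2,4,6-trichlorobenzoic anhydride | C/C=C(/C)C(=O)OC(=O)c1c(Cl)cc(Cl)cc1Cl | intermediate
10 | (2S,3R)-5-acetyl-6-hydroxy-2-(2-hydroxypropan-2-yl)-2,3-dihydro-1-benzofuran-3-yl (2Z)-2-methylbut-2-enoate | CC(C)(O)[C@H]1Oc2cc(O)c(C(C)=O)cc2[C@H]1OC(=O)/C(C)=C\C | intermediate
11 | (2R,3R)-5-acetyl-6-hydroxy-2-(prop-1-en-2-yl)-2,3-dihydro-1-benzofuran-3-yl (2Z)-2-methylbut-2-enoate | C=C(C)[C@H]1Oc2cc(O)c(C(C)=O)cc2[C@H]1OC(=O)/C(C)=C\C | intermediate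
12 | (2R,3R)-5-acetyl-6-hydroxy-2-(3-hydroxyprop-1-en-2-yl)-2,3-dihydro-1-benzofuran-3-yl (2Z)-2-methylbut-2-enoate | C=C(CO)[C@H]1Oc2cc(O)c(C(C)=O)cc2[C@H]1OC(=O)/C(C)=C\C | intermediate
13 | (2R,3R)-2-[3-(acetyloxy)prop-1-en-2-yl]-5-acetyl-6-hydroxy-2,3-dihydro-1-benzofuran-3-yl (2Z)-2-methylbut-2-enoate | C=C(COC(C)=O)[C@H]1Oc2cc(O)c(C(C)=O)cc2[C@H]1OC(=O)/C(C)=C\C | target

## Step count and least certain steps

Total step count: 8. Longest linear sequence: 7 steps (steps 1, 2, 3, 5, 6, 7 and 8, from 1 to 13); step 4 is a one-step side branch.

**Step 3 (key step, proposed new method).** Three things are most likely to go wrong.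
- Hydroxyalkylation at the wrong ring carbon: the position between the two oxygens is electronically the most activated and either titanium could deliver the aldehyde there.
- Sluggish C–C bond formation: the acetyl group lowers the nucleophilicity of the phenolate, which gives time for Lewis-acid opening of the epoxide or for further arylation of the new benzylic alkoxide.
- Incomplete anti selectivity at the carbonyl, which would lead to the trans ring isomer after closure.

The fallback uses known chemistry, sets out from 4 and returns at 7. Iodination of 4 with ICl in AcOH, which under non-basic conditions substitutes para to the chelated hydroxyl, should give 1-(2,4-dihydroxy-5-iodophenyl)ethanone F1. Silylation (t-BuMe2SiCl, imidazole, DMF) gives 1-[2,4-bis(tert-butyldimethylsilyloxy)-5-iodophenyl]ethanone F2. A Nozaki–Hiyama–Kishi coupling of F2 with 3 (CrCl2, catalytic NiCl2, DMF), which is aldehyde-selective and tolerates the ketone, gives 1-{2,4-bis(tert-butyldimethylsilyloxy)-5-[(R)-[(2R)-3,3-dimethyloxiran-2-yl](hydroxy)methyl]phenyl}ethanone F3 together with its carbinol epimer, to be separated. Bu4NF in THF then frees the phenoxides; 6 forms and closes to 7 as in step 3, with K2CO3/MeOH if needed. The C–I bond fixes the ring position; the cost is three more steps and weaker facial control.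

**Step 5.** Possible failures are isomerisation of the angelate to the tiglate, competing acylation of the phenol, and ionisation of the benzylic ester once formed, since a phenoxide para to the benzylic carbon can expel carboxylate and lead on to the benzofuran. The fallback builds the Z alkene after the ester bond; it sets out from 7 and returns at 10. Esterification of 7 with 2-[bis(2,2,2-trifluoroethoxy)phosphoryl]propanoic acid (carbodiimide, catalytic 4-dimethylaminopyridine, harmless here because no alkene is present) gives (2S,3R)-5-acetyl-6-hydroxy-2-(2-hydroxypropan-2-yl)-2,3-dihydro-1-benzofuran-3-yl 2-[bis(2,2,2-trifluoroethoxy)phosphoryl]propanoate F4. Still–Gennari olefination of F4 with acetaldehyde (KN(SiMe3)2, 18-crown-6, THF, −78 °C, one extra equivalent of base for the phenol) should give the Z-trisubstituted alkene of 10 under kinetic control.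

**Step 6.** The main risk is loss of angelic acid with aromatisation to a benzofuran, because the C3–O bond is benzylic and anti to the hydrogen on C2. Elimination toward C2–H or chloride substitution at the tertiary carbon are lesser risks. The fallback removes the ester from the dehydration step; it sets out from 7 and returns at 11.
- Silylation of the C3 and phenolic hydroxyls (Et3SiCl, imidazole; the tertiary alcohol is left) gives 1-[(2S,3R)-2-(2-hydroxypropan-2-yl)-3,6-bis(triethylsilyloxy)-2,3-dihydro-1-benzofuran-5-yl]ethanone F5.
- Dehydration of F5 (SOCl2, pyridine) gives 1-[(2R,3R)-2-(prop-1-en-2-yl)-3,6-bis(triethylsilyloxy)-2,3-dihydro-1-benzofuran-5-yl]ethanone F6; a silyl ether at C3 is a far poorer leaving group than an ester.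
- Desilylation (Bu4NF buffered with AcOH) gives 1-[(2R,3R)-3,6-dihydroxy-2-(prop-1-en-2-yl)-2,3-dihydro-1-benzofuran-5-yl]ethanone F7.
- Acylation of F7 with 9 as in step 5 gives 11.

**Step 7.** Possible failures are over-oxidation of the allylic alcohol to the enal, slow conversion of a 1,1-disubstituted alkene next to an oxygenated carbon, and oxidation α to the aryl ketone on forcing. The fallback avoids selenium; it sets out from 11, returns at 13 and replaces steps 7 and 8.
- Dihydroxylation of the more electron-rich terminal alkene (catalytic OsO4, N-methylmorpholine N-oxide) gives (2S,3R)-5-acetyl-2-(1,2-dihydroxypropan-2-yl)-6-hydroxy-2,3-dihydro-1-benzofuran-3-yl (2Z)-2-methylbut-2-enoate F8, as a mixture at the new carbinol centre, which is later destroyed.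
- Acetylation of the primary hydroxyl (Ac2O, pyridine, 0 °C) gives (2S,3R)-2-[1-(acetyloxy)-2-hydroxypropan-2-yl]-5-acetyl-6-hydroxy-2,3-dihydro-1-benzofuran-3-yl (2Z)-2-methylbut-2-enoate F9.
- Dehydration of F9 toward the methyl group (SOCl2, pyridine) gives 13.

## Further compounds

F1 | step 3 | 1-(2,4-dihydroxy-5-iodophenyl)ethanone | CC(=O)c1cc(I)c(O)cc1O
F2 | step 3 | 1-[2,4-bis(tert-butyldimethylsilyloxy)-5-iodophenyl]ethanone | CC(=O)c1cc(I)c(O[Si](C)(C)C(C)(C)C)cc1O[Si](C)(C)C(C)(C)C
F3 | step 3 | 1-{2,4-bis(tert-butyldimethylsilyloxy)-5-[(R)-[(2R)-3,3-dimethyloxiran-2-yl](hydroxy)methyl]phenyl}ethanone | CC(=O)c1cc([C@@H](O)[C@H]2OC2(C)C)c(O[Si](C)(C)C(C)(C)C)cc1O[Si](C)(C)C(C)(C)C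
F4 | step 5 | (2S,3R)-5-acetyl-6-hydroxy-2-(2-hydroxypropan-2-yl)-2,3-dihydro-1-benzofuran-3-yl 2-[bis(2,2,2-trifluoroethoxy)phosphoryl]propanoate | CC(C)(O)[C@H]1Oc2cc(O)c(C(C)=O)cc2[C@H]1OC(=O)C(C)P(=O)(OCC(F)(F)F)OCC(F)(F)F
F5 | step 6 | 1-[(2S,3R)-2-(2-hydroxypropan-2-yl)-3,6-bis(triethylsilyloxy)-2,3-dihydro-1-benzofuran-5-yl]ethanone | CC(C)(O)[C@H]1Oc2cc(O[Si](CC)(CC)CC)c(C(C)=O)cc2[C@H]1O[Si](CC)(CC)CC
F6 | step 6 | 1-[(2R,3R)-2-(prop-1-en-2-yl)-3,6-bis(triethylsilyloxy)-2,3-dihydro-1-benzofuran-5-yl]ethanone | C=C(C)[C@H]1Oc2cc(O[Si](CC)(CC)CC)c(C(C)=O)cc2[C@H]1O[Si](CC)(CC)CC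
F7 | step 6 | 1-[(2R,3R)-3,6-dihydroxy-2-(prop-1-en-2-yl)-2,3-dihydro-1-benzofuran-5-yl]ethanone | C=C(C)[C@H]1Oc2cc(O)c(C(C)=O)cc2[C@H]1O
F8 | step 7 | (2S,3R)-5-acetyl-2-(1,2-dihydroxypropan-2-yl)-6-hydroxy-2,3-dihydro-1-benzofuran-3-yl (2Z)-2-methylbut-2-enoate | CC(O)(CO)[C@H]1Oc2cc(O)c(C(C)=O)cc2[C@H]1OC(=O)/C(C)=C\C
F9 | step 7 | (2S,3R)-2-[1-(acetyloxy)-2-hydroxypropan-2-yl]-5-acetyl-6-hydroxy-2,3-dihydro-1-benzofuran-3-yl (2Z)-2-methylbut-2-enoate | CC(O)(COC(C)=O)[C@H]1Oc2cc(O)c(C(C)=O)cc2[C@H]1OC(=O)/C(C)=C\C
A1 | alternative 1 | 1-[(2R,3R)-3-(tert-butyldimethylsilyloxy)-2-{3-(tert-butyldimethylsilyloxy)prop-1-en-2-yl}-6-ethoxy-2,3-dihydro-1-benzofuran-5-yl]ethanone | C=C(CO[Si](C)(C)C(C)(C)C)[C@H]1Oc2cc(OCC)c(C(C)=O)cc2[C@H]1O[Si](C)(C)C(C)(C)C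
A2 | alternative 1 | (3R,4R)-3-(tert-butyldimethylsilyloxy)-5-[(tert-butyldimethylsilyloxy)methyl]-4-(ethynyloxy)hex-5-en-1-yne | C=C(CO[Si](C)(C)C(C)(C)C)[C@@H](OC#C)[C@H](O[Si](C)(C)C(C)(C)C)C#C
A3 | alternative 1 | 4-ethoxybut-3-yn-2-one | CCOC#CC(C)=O
A4 | alternative 2 | 1-[(2R,3R)-2-(3-acetoxyprop-1-en-2-yl)-3-hydroxy-6-(triisopropylsilyloxy)-2,3-dihydro-1-benzofuran-5-yl]ethanone | C=C(COC(C)=O)[C@H]1Oc2cc(O[Si](C(C)C)(C(C)C)C(C)C)c(C(C)=O)cc2[C@H]1O
A5 | alternative 2 | 2-{[4-acetyl-2-formyl-5-(triisopropylsilyloxy)phenoxy]methylidene}propane-1,3-diyl diacetate | CC(=O)OCC(COC(C)=O)=COc1cc(O[Si](C(C)C)(C(C)C)C(C)C)c(C(C)=O)cc1C=O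
A6 | alternative 3 | 1-[(2R,3R)-3-(tert-butyldimethylsilyloxy)-2-{3-(tert-butyldimethylsilyloxy)prop-1-en-2-yl}-6-hydroxy-2,3-dihydro-1-benzofuran-5-yl]ethanone | C=C(CO[Si](C)(C)C(C)(C)C)[C@H]1Oc2cc(O)c(C(C)=O)cc2[C@H]1O[Si](C)(C)C(C)(C)C
A7 | alternative 3 | (2R,3R)-3-(tert-butyldimethylsilyloxy)-2-[3-(tert-butyldimethylsilyloxy)prop-1-en-2-yl]-5-[2-(tert-butyldimethylsilyloxy)-2-methoxyethenyl]-2,3-dihydrofuran | C=C(CO[Si](C)(C)C(C)(C)C)[C@H]1OC(C=C(OC)O[Si](C)(C)C(C)(C)C)=C[C@H]1O[Si](C)(C)C(C)(C)C
A8 | alternative 3 | but-3-yn-2-one | C#CC(C)=O
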